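**Convention.** The ring numbering of the target (C1–C15, defined in the first section) is kept for every intermediate.

## The problem

The target 26 is a ten-membered carbocycle. Its ring carbons are numbered C1 (lactone O–CH), C2=C3, C4 (ketone), C5, C6, C7 (carbinol), C8, C9 (acyloxy CH) and C10 (fusion CH). A cis-fused α-methylene-γ-lactone (O–C12(=O)–C11(=C13H2)) spans C1/C10, C3 carries the hydroxymethyl carbon C15, C7 carries a methyl group (C14) and a free tertiary hydroxyl, and O9 carries an (R)-2-methylbutanoate.

A ring of this size with a Z enone, a ketone and two fusion centres is not closed by a routine cyclisation, so the place and moment of ring closure must be chosen with care. Four ring stereocentres (1S, 7R, 9R, 10R) and one in the side chain must be set. C9 and C10 are neighbours and can be made in one bond-forming event. C1 lies next to C10 but bears the oxygen that is best introduced last. C7 is a quaternary carbinol insulated by CH2 groups on both sides, so it neither controls nor is controlled by the other centres and is best taken from the chiral pool.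

The finished molecule tolerates little. The α-methylene lactone and the enone are Michael acceptors, C10–H is doubly allylic, the C9 ester lies β to that acidic position, the primary allylic alcohol is easily oxidised or acylated, and the C7 hydroxyl can add across the ring to the C4 ketone.

The enabling feature is the array O1–C1–C2=C3–C15–OH. An allylic carboxylate with a hydroxymethyl group on the distal alkene carbon is what results when the C12 acid adds in a 1,4 sense to a C1=C2 alkene flanked by a C3–O–C15 spiro-epoxide. Under zerovalent palladium the lactone, the C1 stereocentre, the Z enone and the free C15 hydroxyl then arise together in a neutral step, and the stereochemical problem at C1 is moved to an epoxide carbon that a catalyst-controlled epoxidation can set.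

## Retrosynthesis

**26 ⇒ 25.** Only the O–Si bond at C7 is cut. A tertiary triethylsilyl ether is kept through the whole route because a free C7 hydroxyl would form a lactol with the C4 aldehyde, bind the titanium and chromium reagents and add to the C4 ketone. The forward step is a buffered fluoride desilylation that must leave the esters, the enone and the lactone alone.

**25 ⇒ 23 (key disconnection).** The C1–O lactone bond is cut with transposition: the alkene returns from C2=C3 to C1=C2 and the C15 hydroxyl folds back into a C3/C15 spiro-epoxide. The neighbouring cuts are less attractive. Esterification onto a preformed C1 alcohol would need C1 set on its own and C15 protected, and closing the ring with the lactone already present carries two Michael acceptors through a macrocyclisation. The precursor 23 has no C1 stereocentre, no enone and no free allylic alcohol; it has instead a C3 epoxide centre that a reagent can set. The forward reaction must ionise the epoxide anti to palladium, deliver the carboxylate to C1 anti to the metal, and give the Z alkene.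

**23 ⇒ 21 ⇒ 20.** Two functional-group changes. The free acid cannot pass through organometallic, titanium or ruthenium chemistry, so it is carried as the methyl ester 21. The C4 ketone is carried as a carbinol in 20 because that hydroxyl is needed to direct the epoxidation. The forward steps ask for an oxidation next to an epoxide and for cleavage of a methyl ester beside the hindered C9 ester.

**20 ⇒ 19.** The ring is opened at C1=C2 (ring-closing metathesis). This is the only disubstituted ring alkene of the sequence, and both partners are plain vinyl groups that arrive with the fragments at no extra cost. A closure at C3–C4 or C9–C10 would need a vinyl halide or an allylic halide next to the epoxide. The precursor 19 is acyclic with every stereocentre in place. The forward step must favour cyclisation over oligomerisation and give the Z alkene.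

**19 ⇒ 18 ⇒ 15 + 17.** The epoxide is traced to the C3=C15 alkene of a dienol, and the C3–C4 bond to the C4 aldehyde 15 and the dienyl Grignard reagent 17. C3 relays its configuration to C1 and lies far from every permanent stereocentre, so only a reagent-controlled epoxidation of an allylic alcohol can set it; this is why C4 is a carbinol for a time. The addition cannot control C4, so the epoxidation is run as a kinetic resolution and at most half of 18 is used. That is the price of fixing C3 by reagent control. Reagent 17 brings C1, C2, C3 and C15 in one piece.

**15 ⇒ 13 ⇒ 11 + 12.** The C4 aldehyde is unmasked from the trisubstituted alkene of the linalool chain, which serves as a protecting-group-free aldehyde equivalent through the early steps. The C9 ester comes from acid 12. Ozone must pick the electron-rich alkene over the vinyl group and the acrylate.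

**11 ⇒ 5 + 9.** The C9–C10 bond is cut. One carbonyl allylation sets both C9 and C10, and bromide 9 delivers C1 (as a vinyl group ready for metathesis), C10, C11, C12 and C13, the complete lactone carbon set. An aldol route to the same bond would need several further steps to build the α-methylene ester. The forward reaction must react at the central carbon of the pentadienyl unit, give the syn relationship of C9–O and the C10 vinyl group, and choose the aldehyde face by catalyst control, since C7 cannot.

**Fragments.** Aldehyde 5 comes from alcohol 4, silyl ether 2 and (R)-linalool 1, which supplies C4–C9, C14 and the C7 configuration; its vinyl group becomes C8–C9 by hydroboration. Bromide 9 comes from the Morita–Baylis–Hillman adduct 8 of acrolein 6 and methyl acrylate 7. Reagent 17 comes from chloroprene 16.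

## Roads not taken

**Alternative 1:** The ring is cut at C6–C7 and traced to a six-membered ring B (C1, C2, C3, C4, C9, C10) whose C4–C9 bond breaks in an anionic oxy-Cope rearrangement. The potassium alkoxide of a C9 carbinol undergoes a [3,3] shift and gives the ten-membered ketone A1 with a C4 methyl enol ether and the quaternary C7.

- Merits: the medium ring is formed without high dilution in a strongly driven pericyclic step, the Z C2=C3 geometry is inherited from the cyclohexene, and C1/C10 can be related on a six-membered ring.
- Weak points: C7 is created in the rearrangement from a fully substituted enol ether terminus, so its configuration depends on chair-versus-boat preference. C9 arrives as a ketone and must be reduced selectively next to C10. The lactone still has to be built from a silyloxyethyl side chain by oxidation, lactonisation and methylenation. A1 carries four kinds of protecting group, one of them an acetal whose removal needs acid.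
- Comparison: for ring formation this road is more dependable than the metathesis of step 12. The chosen plan offsets that with C7 from linalool, far fewer protecting-group operations, and one step that delivers lactone, enone and C15 hydroxyl together.

**Alternative 2:** The cut is C10–C11 with C11=C13. A phosphonoacetate ester on O1 is deprotonated, its anion opens a trans C9/C10 epoxide at C10, and the phosphonate is then methylenated with formaldehyde to give the acyclic α-methylene lactone A2 with a free C9 hydroxyl.

- Merits: C9 and C10 come from a stereospecific epoxide opening, the lactone and its methylene group are made in one flask, and the C9 hydroxyl emerges free, so no ester differentiation like that of step 14 is needed.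
- Weak points: the ring is still open in A2 and must be closed later with the α-methylene lactone present. The stabilised anion may open the epoxide slowly or at C9. The allylic C1–O bond and a Z vinyl iodide must be carried through basic steps, and C1 needs its own stereocontrol early.
- Comparison: this road is stronger for C9/C10 than the catalyst-controlled allylation of step 6. The chosen plan offsets that with one C–C bond formation from two simple fragments for the same pair, and ring closure before any Michael acceptor of the target exists.

**Alternative 3:** The ring is cut at C3–C4. CrCl2 with catalytic NiCl2 converts a C3 vinyl iodide into a vinylchromium species that adds to a C4 aldehyde and gives the ten-membered allylic alcohol A3 as both C4 epimers, to be oxidised to the enone.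

- Merits: the plan is convergent, this type of closure has a good record for strained rings and tolerates esters and lactones, and the C4 configuration is irrelevant.
- Weak points: it is the last C–C bond, so the lactone, the C9 ester and a Z vinyl iodide next to the ionisable C1–O bond must all be carried to that point. C1 has to be set by a separate method, C15 needs a protecting group, and a large excess of CrCl2 is required.
- Comparison: for the ring closure itself this road is probably safer than step 12. The chosen plan offsets that with an end-game that sets C1 by transfer from an epoxide and frees C15 without any protecting group.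

Key step: step 15

**Assumptions.** Acrolein is added as a fifth commercial starting material because bromide 9 requires it. The enantiomer of the chromium ligand in step 6 is chosen so that the Si face of C9 is attacked.

## Route

Step 1
Reactants: 1 (R)-linalool
Product: 2 (3R)-3,7-dimethyl-3-(triethylsilyloxy)octa-1,6-diene
Conditions: TESOTf, 2,6-lutidine, CH2Cl2, −78 → 0 °C
Reagents that add atoms: triethylsilyl trifluoromethanesulfonate, CC[Si](CC)(CC)OS(=O)(=O)C(F)(F)F
Why: Silyl ether protection: a silyl triflate with a hindered pyridine base should silylate the tertiary allylic alcohol without ionising it; the C7 stereocentre comes unchanged from the chiral pool.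

Step 2
Reactants: 2 (3R)-3,7-dimethyl-3-(triethylsilyloxy)octa-1,6-diene
Product: 4 (3R)-3,7-dimethyl-3-(triethylsilyloxy)oct-6-en-1-ol, via B-alkyl-9-borabicyclononane 3 (not isolated)
Conditions: 9-BBN, THF, 0 °C → rt; then NaOH, H2O2, 0 °C
Reagents that add atoms: hydrogen peroxide, OO; 9-borabicyclo[3.3.1]nonane, B1C2CCCC1CCC2 (boron of 3 only)
Why: Hydroboration–oxidation: 9-BBN adds to the monosubstituted C8=C9 alkene much faster than to the trisubstituted one and places boron on the terminal carbon; alkaline peroxide then converts the C–B bond into the C9 primary alcohol.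

Step 3
Reactants: 4 (3R)-3,7-dimethyl-3-(triethylsilyloxy)oct-6-en-1-ol
Product: 5 (3R)-3,7-dimethyl-3-(triethylsilyloxy)oct-6-enal
Conditions: Dess–Martin periodinane, pyridine, CH2Cl2, 0 °C → rt
Reagents that add atoms: none
Why: Dess–Martin oxidation should give the β-silyloxy aldehyde under buffered, non-basic conditions, so neither loss of the C7 oxygen nor over-oxidation is expected.

Step 4
Reactants: 6 acrolein; 7 methyl acrylate
Product: 8 methyl 3-hydroxy-2-methylidenepent-4-enoate (racemic)
Conditions: DABCO (cat.), methyl acrylate in excess, slow addition of acrolein, rt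
Reagents that add atoms: none
Why: Morita–Baylis–Hillman reaction: the ammonium enolate formed from DABCO and the acrylate adds to the aldehyde carbon of acrolein, which is kept at low concentration; the carbinol centre is racemic and is erased in step 5.

Step 5
Reactants: 8 methyl 3-hydroxy-2-methylidenepent-4-enoate (racemic)
Product: 9 methyl (2Z)-2-(bromomethyl)penta-2,4-dienoate
Conditions: PBr3, Et2O, −10 → 0 °C
Reagents that add atoms: phosphorus tribromide, BrP(Br)Br
Why: Bromination of a Morita–Baylis–Hillman alcohol with allylic transposition (SN2′) should give the conjugated primary bromide with the vinyl group cis to CH2Br, the favoured geometry; a regioisomeric bromide at the diene terminus would give the same pentadienyl metal in step 6.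

Step 6
Reactants: 5 (3R)-3,7-dimethyl-3-(triethylsilyloxy)oct-6-enal; 9 methyl (2Z)-2-(bromomethyl)penta-2,4-dienoate
Product: 11 methyl (3R,4R,6R)-3-ethenyl-4-hydroxy-6,10-dimethyl-2-methylidene-6-(triethylsilyloxy)undec-9-enoate (9R,10R in target numbering), via C9 trimethylsilyl ether 10 (not isolated)
Conditions: CrCl2 (10 mol %), chiral carbazole bis(oxazoline) ligand (12 mol %), Mn powder, TMSCl, Et3N (cat.), THF, 0 °C → rt; then aqueous citric acid, THF, 0 °C
Reagents that add atoms: chlorotrimethylsilane, C[Si](C)(C)Cl (silyl group of 10 only)
Why: Catalytic asymmetric Nozaki–Hiyama allylation with a 2-(alkoxycarbonyl)allyl bromide: the pentadienylchromium species from 9 adds through its central carbon in a closed chair transition state, and both its metallotropic forms (vinyl cis to the CH2–metal arm, or E when the metal sits at the diene terminus) give the same syn arrangement of C9–O and the C10 vinyl group. The ligand selects the Si face of the aldehyde (9R), since the quaternary C7 centre cannot bias it, and silyl ether 10 keeps the C9 oxygen from closing onto the ester until the mild acid work-up.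

Step 7
Reactants: 11 methyl (3R,4R,6R)-3-ethenyl-4-hydroxy-6,10-dimethyl-2-methylidene-6-(triethylsilyloxy)undec-9-enoate; 12 (R)-2-methylbutanoic acid
Product: 13 methyl (3R,4R,6R)-3-ethenyl-6,10-dimethyl-2-methylidene-4-[(2R)-2-methylbutanoyloxy]-6-(triethylsilyloxy)undec-9-enoate
Conditions: DCC, DMAP (cat.), CH2Cl2, 0 °C → rt
Reagents that add atoms: none
Why: Steglich esterification of the secondary C9 alcohol; carbodiimide activation at 0 °C with little DMAP should keep the α-stereocentre of the acid intact and caps the hydroxyl before it can lactonise onto C12.

Step 8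
Reactants: 13 methyl (3R,4R,6R)-3-ethenyl-6,10-dimethyl-2-methylidene-4-[(2R)-2-methylbutanoyloxy]-6-(triethylsilyloxy)undec-9-enoate
Product: 15 methyl (3R,4R,6R)-3-ethenyl-6-methyl-2-methylidene-4-[(2R)-2-methylbutanoyloxy]-9-oxo-6-(triethylsilyloxy)nonanoate (C4 aldehyde), via secondary ozonide 14 (not isolated)
Conditions: O3, CH2Cl2, −78 °C, Sudan red 7B as end-point indicator; then PPh3, −78 °C → rt
Reagents that add atoms: ozone, [O-][O+]=O
Why: Ozonolysis with reductive work-up: ozone attacks the electron-rich trisubstituted alkene much faster than the vinyl group or the acrylate, and stopping at the indicator end-point followed by phosphine reduction of the ozonide should give the C4 aldehyde.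

Step 9
Reactants: 16 chloroprene
Product: 17 buta-1,3-dien-2-ylmagnesium chloride (THF solution)
Conditions: Mg turnings, ZnCl2 (cat.), 1,2-dibromoethane (initiator), THF, reflux
Reagents that add atoms: magnesium, [Mg]
Why: Grignard formation from a vinylic chloride, promoted by ZnCl2 and an initiator; the solution is titrated and used directly.

Step 10
Reactants: 15 methyl (3R,4R,6R)-3-ethenyl-6-methyl-2-methylidene-4-[(2R)-2-methylbutanoyloxy]-9-oxo-6-(triethylsilyloxy)nonanoate; 17 buta-1,3-dien-2-ylmagnesium chloride
Product: 18 methyl (3R,4R,6R,9RS)-3-ethenyl-9-hydroxy-6-methyl-2,10-dimethylidene-4-[(2R)-2-methylbutanoyloxy]-6-(triethylsilyloxy)dodec-11-enoate (C4 dienol as both C4 epimers)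
Conditions: CeCl3, THF, −78 °C; then aqueous NH4Cl
Reagents that add atoms: none
Why: Carbonyl addition of the organocerium reagent formed from 17 and CeCl3: at −78 °C it should add to the aldehyde and not to the two esters or the acrylate, and it is too weakly basic to deprotonate C10. C4 is not controlled, and both epimers go on to step 11.

Step 11
Reactants: 18 C4 dienol as both C4 epimers
Product: 19 methyl (3R,4R,6R,9R)-3-ethenyl-9-[(2S)-2-ethenyloxiran-2-yl]-9-hydroxy-6-methyl-2-methylidene-4-[(2R)-2-methylbutanoyloxy]-6-(triethylsilyloxy)nonanoate (3S,4R in target numbering)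
Conditions: Ti(OiPr)4 (15 mol %), D-(−)-diethyl tartrate (20 mol %), t-BuOOH (0.6 equiv), 4 Å molecular sieves, CH2Cl2, −20 °C
Reagents that add atoms: tert-butyl hydroperoxide, CC(C)(C)OO
Why: Sharpless asymmetric epoxidation run as a kinetic resolution: with D-(−)-diethyl tartrate oxygen is delivered to the face of C3=C15 that makes C3 S, and only the 4R epimer fits the Ti(OiPr)4/tartrate complex and reacts at a useful rate, giving the anti epoxy alcohol. The 4S epimer is left behind and separated; the C10 vinyl group and the acrylate are not allylic alcohols and should stay untouched.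

Step 12
Reactants: 19 acyclic (3S,4R)-epoxy alcohol
Product: 20 methyl 2-[(1Z,3S,4R,7R,9R,10R)-3,15-epoxy-4-hydroxy-7-methyl-9-[(2R)-2-methylbutanoyloxy]-7-(triethylsilyloxy)cyclodec-1-en-10-yl]prop-2-enoate (target numbering)
Conditions: second-generation Grubbs catalyst RuCl2(=CHPh)(PCy3)(H2IMes) (10 mol %), 1,4-benzoquinone (cat.), toluene (1 mM), 80 °C
Reagents that add atoms: none
Why: Ring-closing metathesis of two monosubstituted alkenes under high dilution with loss of ethene; the quaternary C3 and C7 centres pre-organise the chain, and the less strained Z alkene is expected for a ten-membered ring. Benzoquinone suppresses ruthenium hydride migration of the skipped diene at C10.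

Step 13
Reactants: 20 ten-membered (3S,4R)-epoxy alcohol
Product: 21 methyl 2-[(1Z,3S,7R,9R,10R)-3,15-epoxy-7-methyl-9-[(2R)-2-methylbutanoyloxy]-4-oxo-7-(triethylsilyloxy)cyclodec-1-en-10-yl]prop-2-enoate
Conditions: Dess–Martin periodinane, pyridine, CH2Cl2, 0 °C → rt
Reagents that add atoms: none
Why: Dess–Martin oxidation of the C4 carbinol next to the epoxide under pyridine buffering should give the α,β-epoxy ketone and removes the temporary C4 stereocentre.

Step 14
Reactants: 21 ten-membered epoxy ketone methyl ester
Product: 23 2-[(1Z,3S,7R,9R,10R)-3,15-epoxy-7-methyl-9-[(2R)-2-methylbutanoyloxy]-4-oxo-7-(triethylsilyloxy)cyclodec-1-en-10-yl]prop-2-enoic acid, via trimethylstannyl ester 22 (not isolated)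
Conditions: Me3SnOH, 1,2-dichloroethane, 60 °C; then cold aqueous KHSO4 wash
Reagents that add atoms: trimethyltin hydroxide, C[Sn](C)(C)O (one oxygen of 23; tin of 22 only)
Why: Me3SnOH cleaves methyl esters under neutral conditions by delivering hydroxide from tin to the unhindered methyl ester, while the α-branched ester on the secondary C9 oxygen is far more hindered. The acid is released from stannyl ester 22 by a brief, cold, weakly acidic wash that the epoxide should survive.

Step 15
Reactants: 23 ten-membered (Z)-C1=C2 vinyl spiro-epoxide with free C12 acid
Product: 25 C7 triethylsilyl ether of the target (1S,7R,9R,10R; Z-C2=C3), via π-allylpalladium zwitterion 24 (not isolated)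
Conditions: Pd(PPh3)4 (5 mol %), THF (5 mM), 0 °C → rt
Reagents that add atoms: tetrakis(triphenylphosphine)palladium, [Pd].c1ccc(cc1)P(c1ccccc1)c1ccccc1.c1ccc(cc1)P(c1ccccc1)c1ccccc1.c1ccc(cc1)P(c1ccccc1)c1ccccc1.c1ccc(cc1)P(c1ccccc1)c1ccccc1 (metal fragment of 24 only)
Why: Pd(PPh3)4 (zerovalent palladium) binds the C1=C2 alkene on the face opposite the C3–O bond and opens the spiro-epoxide with inversion to the zwitterionic π-allyl complex 24 of divalent palladium over C1–C3, whose C15 alkoxide takes the proton of the C12 acid. The carboxylate then attacks C1 on the face away from the metal, which forms the C1–O bond, moves the alkene to C2=C3 and returns zerovalent palladium. The closest known reaction type is the palladium-catalysed 1,4-addition of carboxylic acids to vinyl epoxides (Tsuji–Trost allylic substitution with net retention). The γ-lactone closes in a 5-exo mode (ring O–C12–C11–C10–C1, with the C1–C2 allyl bond outside the ring); attack at C3 would need a seven-membered ring at a quaternary carbon. The new C1 stereocentre is controlled by the C3 epoxide centre through the two inversions, so the C1–O bond should form on the face the epoxide oxygen left, which is also the face the carboxylate on C10 must use for the cis ring fusion (C1 S). The step needs attack at C1 rather than C3, a Z C2=C3 alkene and transfer of configuration without leakage: the tether and the acyl group on C3 direct the nucleophile to the remote allyl terminus C1, the Z geometry of C1=C2 places C10 anti on the allyl unit and the ring is expected to hold C4 anti as well, and intramolecular capture should outrun face exchange of 24 through its oxygen-bound palladium enolate. The acid is the only proton source, so no base or external nucleophile meets the two esters, the silyl ether or the α-methylene unit.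

Step 16
Reactants: 25 C7 triethylsilyl ether of the target
Product: 26 (3aR,4R,6R,10Z,11aS)-6-hydroxy-10-(hydroxymethyl)-6-methyl-3-methylidene-2,9-dioxo-2,3,3a,4,5,6,7,8,9,11a-decahydrocyclodeca[b]furan-4-yl (2R)-2-methylbutanoate
Conditions: HF·pyridine, pyridine, THF, 0 °C → rt
Reagents that add atoms: none
Why: Fluoride cleavage of the tertiary triethylsilyl ether with buffered HF·pyridine; the esters, the α-methylene lactone, the enone and the allylic alcohol should be stable to this reagent and no stereocentre is touched.

## Compound list

1 | (R)-linalool, (3R)-3,7-dimethylocta-1,6-dien-3-ol | CC(C)=CCC[C@@](C)(O)C=C | starting material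
2 | (3R)-3,7-dimethyl-3-(triethylsilyloxy)octa-1,6-diene | CC(C)=CCC[C@@](C)(O[Si](CC)(CC)CC)C=C | intermediate
3 | 9-[(3S)-3,7-dimethyl-3-(triethylsilyloxy)oct-6-en-1-yl]-9-borabicyclo[3.3.1]nonane (not isolated) | CC(C)=CCC[C@@](C)(O[Si](CC)(CC)CC)CCB1C2CCCC1CCC2 | intermediate
4 | (3R)-3,7-dimethyl-3-(triethylsilyloxy)oct-6-en-1-ol | CC(C)=CCC[C@@](C)(O[Si](CC)(CC)CC)CCO | intermediate
5 | (3R)-3,7-dimethyl-3-(triethylsilyloxy)oct-6-enal (C9 aldehyde) | CC(C)=CCC[C@@](C)(O[Si](CC)(CC)CC)CC=O | intermediate
6 | acrolein | C=CC=O | starting material
7 | methyl acrylate | C=CC(=O)OC | starting material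
8 | methyl 3-hydroxy-2-methylidenepent-4-enoate (racemic) | C=CC(O)C(=C)C(=O)OC | intermediate
9 | methyl (2Z)-2-(bromomethyl)penta-2,4-dienoate | C=C/C=C(\CBr)C(=O)OC | intermediate
10 | C9 trimethylsilyl ether of 11 (not isolated) | C=C(C(=O)OC)[C@@H](C=C)[C@H](O[Si](C)(C)C)C[C@](C)(O[Si](CC)(CC)CC)CCC=C(C)C | intermediate
11 | methyl (3R,4R,6R)-3-ethenyl-4-hydroxy-6,10-dimethyl-2-methylidene-6-(triethylsilyloxy)undec-9-enoate | C=C(C(=O)OC)[C@@H](C=C)[C@H](O)C[C@](C)(O[Si](CC)(CC)CC)CCC=C(C)C | intermediate
12 | (R)-2-methylbutanoic acid | CC[C@@H](C)C(=O)O | starting material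
13 | methyl (3R,4R,6R)-3-ethenyl-6,10-dimethyl-2-methylidene-4-[(2R)-2-methylbutanoyloxy]-6-(triethylsilyloxy)undec-9-enoate | C=C(C(=O)OC)[C@@H](C=C)[C@H](OC(=O)[C@H](C)CC)C[C@](C)(O[Si](CC)(CC)CC)CCC=C(C)C | intermediate
14 | secondary ozonide (3,3-dimethyl-1,2,4-trioxolane) of the C4 alkene of 13, epimers at the trioxolane CH (not isolated) | C=C(C(=O)OC)[C@@H](C=C)[C@H](OC(=O)[C@H](C)CC)C[C@](C)(O[Si](CC)(CC)CC)CCC1OOC(C)(C)O1 | intermediate
15 | methyl (3R,4R,6R)-3-ethenyl-6-methyl-2-methylidene-4-[(2R)-2-methylbutanoyloxy]-9-oxo-6-(triethylsilyloxy)nonanoate (C4 aldehyde) | C=C(C(=O)OC)[C@@H](C=C)[C@H](OC(=O)[C@H](C)CC)C[C@](C)(O[Si](CC)(CC)CC)CCC=O | intermediate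
16 | chloroprene, 2-chlorobuta-1,3-diene | C=CC(Cl)=C | starting material
17 | buta-1,3-dien-2-ylmagnesium chloride | C=CC(=C)[Mg]Cl | intermediate
18 | methyl (3R,4R,6R,9RS)-3-ethenyl-9-hydroxy-6-methyl-2,10-dimethylidene-4-[(2R)-2-methylbutanoyloxy]-6-(triethylsilyloxy)dodec-11-enoate (both C4 epimers) | C=C(C(=O)OC)[C@@H](C=C)[C@H](OC(=O)[C@H](C)CC)C[C@](C)(O[Si](CC)(CC)CC)CCC(O)C(=C)C=C | intermediate
19 | methyl (3R,4R,6R,9R)-3-ethenyl-9-[(2S)-2-ethenyloxiran-2-yl]-9-hydroxy-6-methyl-2-methylidene-4-[(2R)-2-methylbutanoyloxy]-6-(triethylsilyloxy)nonanoate (3S,4R in target numbering) | C=C(C(=O)OC)[C@@H](C=C)[C@H](OC(=O)[C@H](C)CC)C[C@](C)(O[Si](CC)(CC)CC)CC[C@@H](O)[C@]1(C=C)CO1 | intermediate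
20 | ten-membered (1Z,3S,4R,7R,9R,10R)-3,15-epoxy-4-ol, methyl ester at C12, triethylsilyl ether at C7, (2R)-2-methylbutanoate at C9 | COC(=O)C(=C)[C@H]1/C=C\[C@]2(CO2)[C@H](O)CC[C@@](C)(O[Si](CC)(CC)CC)C[C@H]1OC(=O)[C@H](C)CC | intermediate
21 | ten-membered (1Z,3S,7R,9R,10R)-3,15-epoxy-4-ketone, methyl ester at C12 | COC(=O)C(=C)[C@H]1/C=C\[C@]2(CO2)C(=O)CC[C@@](C)(O[Si](CC)(CC)CC)C[C@H]1OC(=O)[C@H](C)CC | intermediate
22 | trimethylstannyl ester of 23 (not isolated) | C[Sn](C)(C)OC(=O)C(=C)[C@H]1/C=C\[C@]2(CO2)C(=O)CC[C@@](C)(O[Si](CC)(CC)CC)C[C@H]1OC(=O)[C@H](C)CC | intermediate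
23 | ten-membered (1Z,3S,7R,9R,10R)-3,15-epoxy-4-ketone with free C12 acrylic acid | OC(=O)C(=C)[C@H]1/C=C\[C@]2(CO2)C(=O)CC[C@@](C)(O[Si](CC)(CC)CC)C[C@H]1OC(=O)[C@H](C)CC | intermediate
24 | zwitterionic π-allyl complex of divalent palladium over C1–C3 with two PPh3 ligands, C12 carboxylate and C15 hydroxyl; drawn in its C1-bound form, metal on the face opposite the former epoxide oxygen (not isolated) | [O-]C(=O)C(=C)[C@H]1[C@H]([Pd+]([P](c2ccccc2)(c2ccccc2)c2ccccc2)[P](c2ccccc2)(c2ccccc2)c2ccccc2)/C=C(/CO)C(=O)CC[C@@](C)(O[Si](CC)(CC)CC)C[C@H]1OC(=O)[C@H](C)CC | intermediate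
25 | C7 triethylsilyl ether of 26 (1S,7R,9R,10R; Z-C2=C3) | C=C1C(=O)O[C@H]2/C=C(/CO)C(=O)CC[C@@](C)(O[Si](CC)(CC)CC)C[C@@H](OC(=O)[C@H](C)CC)[C@@H]12 | intermediate
26 | (3aR,4R,6R,10Z,11aS)-6-hydroxy-10-(hydroxymethyl)-6-methyl-3-methylidene-2,9-dioxo-2,3,3a,4,5,6,7,8,9,11a-decahydrocyclodeca[b]furan-4-yl (2R)-2-methylbutanoate | C=C1C(=O)O[C@H]2/C=C(/CO)C(=O)CC[C@@](C)(O)C[C@@H](OC(=O)[C@H](C)CC)[C@@H]12 | target

## Step count and least certain steps

Total step count: 16. Longest linear sequence: 13 steps (steps 1–3, 6–8 and 10–16, from (R)-linalool).

**Step 15 (key step).** The most likely failure is ionisation through the other rotamer about C2–C3, or face exchange of the allyl complex through its palladium enolate. Either would give the C1 epimer with an E alkene; the strained anti,anti allyl unit in a ten-membered ring makes this a real possibility. Palladium-induced isomerisation of the epoxy ketone or β-hydride loss from C10 are lesser risks.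

**Step 12.** Oligomerisation may win over cyclisation, because the ring is strained and both alkenes sit on branched carbons, one of them a quaternary epoxide carbon that engages the ruthenium carbene slowly. Partial formation of the E alkene is a second risk.

The fallback closes the ring before the epoxide exists and sets out from 18. The same catalyst should join the C10 vinyl group to the unhindered terminal vinyl group of the diene and give the cyclic dienol F1 (Z-C1=C2, exocyclic C3=C15, both C4 epimers). The Sharpless kinetic-resolution epoxidation of step 11, applied to F1, then epoxidises the exocyclic alkene of the 4R epimer and comes back to the route at 20.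

**Step 6.** Control of the C9 face by the ligand may be incomplete, since nothing in aldehyde 5 assists it. Isomerisation of the allylchromium species would erode the syn selectivity, and the C9 oxygen may lactonise onto C12 during work-up.

The fallback changes from an allylmetal halide to an allylboronate and sets out from 8 and 5. Acetylation of 8 (Ac2O, DMAP) gives the acetate F2. CuCl-catalysed SN2′ borylation (B2pin2, CuCl, KOAc, DMF) gives the allylboronate F3 with the vinyl group cis to CH2B. Addition of F3 to 5 in toluene with a chiral BINOL-derived phosphoric acid should pass through a closed six-membered transition state that gives the same syn pair, with the acid choosing the aldehyde face. The borate is hydrolysed on work-up and the route is rejoined at 11.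

**Step 14.** The conjugated methyl ester, flanked by a tertiary carbon, may react slowly. At the temperature then needed, hydroxide may attack the epoxy ketone or cleave the C9 ester.

The fallback replaces acyl substitution by a fluoride-induced fragmentation and sets out from 13. Transesterification with 2-(trimethylsilyl)ethanol (Ti(OiPr)4, toluene, 90 °C) should exchange only the unhindered methyl ester and give the silylethyl ester F4. Steps 8 and 10–13 are then repeated on this series: ozonolysis to aldehyde F5, addition of 17 to dienol F6, kinetic-resolution epoxidation to epoxy alcohol F7, ring-closing metathesis to macrocycle F8, and oxidation to ketone F9. Tetrabutylammonium fluoride buffered with acetic acid (THF, 0 °C) should then cleave the silylethyl ester, with the hindered tertiary C7 silyl ether expected to survive, and the route is rejoined at 23.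

**Step 8.** Ozone may also cleave the C1 vinyl group if the end-point is missed.

The fallback uses an electrophilic epoxidation, which discriminates more sharply, and sets out from 13. mCPBA (CH2Cl2, NaHCO3, 0 °C) should epoxidise only the trisubstituted alkene to the epoxide F10, and H5IO6 (THF/Et2O, 0 °C) should cleave it to the aldehyde, coming back to the route at 15.

## Further compounds

F1 | step 12 | ten-membered dienol: (Z)-C1=C2, exocyclic C3=C15, C4 hydroxyl (both epimers), methyl ester at C12 | COC(=O)C(=C)[C@H]1/C=C\C(=C)C(O)CC[C@@](C)(O[Si](CC)(CC)CC)C[C@H]1OC(=O)[C@H](C)CC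
F2 | step 6 | methyl 3-acetoxy-2-methylidenepent-4-enoate (racemic) | C=CC(OC(C)=O)C(=C)C(=O)OC
F3 | step 6 | methyl (2E)-2-[(4,4,5,5-tetramethyl-1,3,2-dioxaborolan-2-yl)methyl]penta-2,4-dienoate | C=C/C=C(\CB1OC(C)(C)C(C)(C)O1)C(=O)OC
F4 | step 14 | 2-(trimethylsilyl)ethyl ester analogue of 13 | C=C(C(=O)OCC[Si](C)(C)C)[C@@H](C=C)[C@H](OC(=O)[C@H](C)CC)C[C@](C)(O[Si](CC)(CC)CC)CCC=C(C)C
F5 | step 14 | 2-(trimethylsilyl)ethyl ester analogue of 15 | C=C(C(=O)OCC[Si](C)(C)C)[C@@H](C=C)[C@H](OC(=O)[C@H](C)CC)C[C@](C)(O[Si](CC)(CC)CC)CCC=O
F6 | step 14 | 2-(trimethylsilyl)ethyl ester analogue of 18 (both C4 epimers) | C=C(C(=O)OCC[Si](C)(C)C)[C@@H](C=C)[C@H](OC(=O)[C@H](C)CC)C[C@](C)(O[Si](CC)(CC)CC)CCC(O)C(=C)C=C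
F7 | step 14 | 2-(trimethylsilyl)ethyl ester analogue of 19 | C=C(C(=O)OCC[Si](C)(C)C)[C@@H](C=C)[C@H](OC(=O)[C@H](C)CC)C[C@](C)(O[Si](CC)(CC)CC)CC[C@@H](O)[C@]1(C=C)CO1
F8 | step 14 | 2-(trimethylsilyl)ethyl ester analogue of 20 | C[Si](C)(C)CCOC(=O)C(=C)[C@H]1/C=C\[C@]2(CO2)[C@H](O)CC[C@@](C)(O[Si](CC)(CC)CC)C[C@H]1OC(=O)[C@H](C)CC
F9 | step 14 | 2-(trimethylsilyl)ethyl ester analogue of 21 | C[Si](C)(C)CCOC(=O)C(=C)[C@H]1/C=C\[C@]2(CO2)C(=O)CC[C@@](C)(O[Si](CC)(CC)CC)C[C@H]1OC(=O)[C@H](C)CC
F10 | step 8 | trisubstituted-alkene epoxide of 13 (epimers at the epoxide CH) | C=C(C(=O)OC)[C@@H](C=C)[C@H](OC(=O)[C@H](C)CC)C[C@](C)(O[Si](CC)(CC)CC)CCC1OC1(C)C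
A1 | alternative 1 | ten-membered C9 ketone with C4 methyl enol ether and quaternary C7 | CC(C)(C)[Si](C)(C)O[C@H]1/C=C(/CO[Si](c2ccccc2)(c2ccccc2)C(C)(C)C)\C(OC)=C\C[C@@](C)(OCOC)CC(=O)[C@H]1CCO[Si](C)(C)C(C)(C)C
A2 | alternative 2 | acyclic α-methylene lactone with free C9 hydroxyl, C4 dimethyl acetal and C3 vinyl iodide | COC(OC)CC[C@@](C)(O[Si](CC)(CC)CC)C[C@@H](O)[C@H]1C(=C)C(=O)O[C@H]1/C=C(\I)CO[Si](C)(C)C(C)(C)C
A3 | alternative 3 | ten-membered C4 allylic alcohol (both C4 epimers) with lactone, C15 silyl ether and C9 ester in place | C=C1C(=O)O[C@H]2/C=C(/CO[Si](C)(C)C(C)(C)C)C(O)CC[C@@](C)(O[Si](CC)(CC)CC)C[C@@H](OC(=O)[C@H](C)CC)[C@@H]12
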